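Numbering used throughout (germacranolide type): lactone C12(=O)–C11(=C13H2)–C7–C8(–O–C12); ring C8, C9 (OH), C10 (Me)=C1, C2 (OH), C3, C4 (Me)=C5, C6 (O‑acyl), C7.

**Plan**
- Cuts, in order: the O6 ester and the O2/O9 PMB ethers, then C11–C12 and C7–C8 in one event, which opens the lactone and the ten-membered ring to an acyclic allenyl aldehyde plus CO2.
- Enabling feature: the α‑methylene‑γ‑butyrolactone O8–C12(=O)–C11(=C13H2)–C7–C8 shares its C7–C8 bond with the (Z,Z)-cyclodeca-1(10),4-diene ring. It is the retron of a 2‑carboxyallyl metal adding to an aldehyde, and that metal is a terminal allene (C7=C11=C13) plus CO2 on Ni(0).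
- Forward: the chain C8→C13 is built linearly by two rounds of ynoate formation and syn‑methylcupration (Z‑C10=C1, then Z‑C4=C5), each followed by reduction/oxidation to a Z‑enal and an asymmetric C–C addition; a Crabbé homologation gives the allene.
- The carbocycle and the lactone arise together in step 19; desilylation, esterification and PMB removal finish the synthesis.
- Stereochemistry: C9 from (S)-glycerate acetonide; C2 by catalyst‑controlled propargylation; C6 by catalyst‑controlled alkynylation; C7 and C8 in the key step (chair transition state, C6 and C9 control); the acyl centre from (R)-2‑methylbutanoic acid.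

Key step: step 19

Remark: in steps 6 and 12 the catalyst antipode is the one that delivers the 2S and the 6R carbinol; (S)-TRIP and (S,S)-ProPhenol are written on the assumption that the facial sense known for simple aldehydes carries over.
Remark: 22 is drawn as the σ‑allyl form without its DBU ligands and without alkylidene geometry, which is expected to be fluxional.

**Route**

Step 1
Reactants: 1 methyl (4S)-2,2-dimethyl-1,3-dioxolane-4-carboxylate
Product: 3 (4R)-4-ethynyl-2,2-dimethyl-1,3-dioxolane, via aldehyde 2 (not isolated)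
Conditions: DIBAL-H, CH2Cl2, −78 °C; then MeOH, Bestmann–Ohira reagent, K2CO3, 0 °C → rt
Reagents that add atoms: dimethyl (1-diazo-2-oxopropyl)phosphonate (Bestmann–Ohira reagent), CC(=O)C(=[N+]=[N-])P(=O)(OC)OC
Why: Half-reduction of the ester followed in the same flask by Seyferth–Gilbert (Bestmann–Ohira) homologation should give the alkyne, with the C9 stereocentre taken unchanged from the chiral pool.

Step 2
Reactants: 3 (4R)-4-ethynyl-2,2-dimethyl-1,3-dioxolane
Product: 4 methyl 3-[(4R)-2,2-dimethyl-1,3-dioxolan-4-yl]prop-2-ynoate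
Conditions: n-BuLi, THF, −78 °C; ClCO2Me, −78 → 0 °C
Reagents that add atoms: methyl chloroformate, COC(=O)Cl
Why: C‑Acylation of the lithium acetylide with a chloroformate is the standard ynoate synthesis and touches no stereocentre.

Step 3
Reactants: 4 methyl 3-[(4R)-2,2-dimethyl-1,3-dioxolan-4-yl]prop-2-ynoate
Product: 5 methyl (2Z)-3-[(4R)-2,2-dimethyl-1,3-dioxolan-4-yl]but-2-enoate
Conditions: Me2CuLi (CuI, 2 MeLi), THF, −78 °C; MeOH at −78 °C, then aq. NH4Cl
Reagents that add atoms: lithium dimethylcuprate, [Li+].C[Cu-]C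
Why: Syn‑carbocupration (conjugate addition) of the Gilman reagent to the ynoate and protonation at −78 °C should place C9 cis to the ester carbon, which fixes the Z geometry of C10=C1.

Step 4
Reactants: 5 methyl (2Z)-3-[(4R)-2,2-dimethyl-1,3-dioxolan-4-yl]but-2-enoate
Product: 6 (2Z)-3-[(4R)-2,2-dimethyl-1,3-dioxolan-4-yl]but-2-en-1-ol
Conditions: DIBAL-H, CH2Cl2, −78 °C
Reagents that add atoms: none
Why: DIBAL-H reduces the conjugated ester 1,2‑selectively to the allylic alcohol without changing the alkene geometry or the acetonide.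

Step 5
Reactants: 6 (2Z)-3-[(4R)-2,2-dimethyl-1,3-dioxolan-4-yl]but-2-en-1-ol
Product: 7 (2Z)-3-[(4R)-2,2-dimethyl-1,3-dioxolan-4-yl]but-2-enal
Conditions: TEMPO (cat.), PhI(OAc)2, CH2Cl2, rt
Reagents that add atoms: none
Why: The oxoammonium (TEMPO/PhI(OAc)2) oxidation of an allylic alcohol is close to neutral, so the Z‑enal should form without Z→E isomerisation.

Step 6
Reactants: 7 (2Z)-3-[(4R)-2,2-dimethyl-1,3-dioxolan-4-yl]but-2-enal
Product: 8 (4S,5Z)-6-[(4R)-2,2-dimethyl-1,3-dioxolan-4-yl]hept-5-en-1-yn-4-ol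
Conditions: allenylboronic acid pinacol ester, (S)-TRIP phosphoric acid (5 mol %), 4 Å MS, toluene, −20 °C
Reagents that add atoms: allenylboronic acid pinacol ester, C=C=CB1OC(C)(C)C(C)(C)O1
Why: Chiral phosphoric acid‑catalysed propargylation (SE2' addition of the allenylboronate through a six‑membered chair held by the catalyst) should set C2 as S under catalyst control, the remote C9 centre having little say.

Step 7
Reactants: 8 (4S,5Z)-6-[(4R)-2,2-dimethyl-1,3-dioxolan-4-yl]hept-5-en-1-yn-4-ol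
Product: 9 (4R)-4-[(2Z,4S)-4-[(4-methoxyphenyl)methoxy]hept-2-en-6-yn-2-yl]-2,2-dimethyl-1,3-dioxolane
Conditions: NaH, PMBCl, Bu4NI (cat.), THF/DMF, 0 °C → rt
Reagents that add atoms: 4-methoxybenzyl chloride, COc1ccc(CCl)cc1
Why: Williamson etherification of the sodium alkoxide installs the PMB ether on O2 without touching the stereocentre.

Step 8
Reactants: 9 (4R)-4-[(2Z,4S)-4-[(4-methoxyphenyl)methoxy]hept-2-en-6-yn-2-yl]-2,2-dimethyl-1,3-dioxolane
Product: 10 methyl (5S,6Z)-7-[(4R)-2,2-dimethyl-1,3-dioxolan-4-yl]-5-[(4-methoxyphenyl)methoxy]oct-6-en-2-ynoate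
Conditions: n-BuLi, THF, −78 °C; ClCO2Me, −78 → 0 °C
Reagents that add atoms: methyl chloroformate, COC(=O)Cl
Why: Selective deprotonation of the terminal alkyne and C‑acylation with the chloroformate gives the second ynoate, as in step 2.

Step 9
Reactants: 10 methyl (5S,6Z)-7-[(4R)-2,2-dimethyl-1,3-dioxolan-4-yl]-5-[(4-methoxyphenyl)methoxy]oct-6-en-2-ynoate
Product: 11 methyl (2Z,5S,6Z)-7-[(4R)-2,2-dimethyl-1,3-dioxolan-4-yl]-5-[(4-methoxyphenyl)methoxy]-3-methylocta-2,6-dienoate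
Conditions: Me2CuLi (CuI, 2 MeLi), THF, −78 °C; MeOH at −78 °C, then aq. NH4Cl
Reagents that add atoms: lithium dimethylcuprate, [Li+].C[Cu-]C
Why: The same syn‑carbocupration/cold protonation should place C3 cis to the ester carbon and so fix the Z geometry of C4=C5.

Step 10
Reactants: 11 methyl (2Z,5S,6Z)-7-[(4R)-2,2-dimethyl-1,3-dioxolan-4-yl]-5-[(4-methoxyphenyl)methoxy]-3-methylocta-2,6-dienoate
Product: 12 (2Z,5S,6Z)-7-[(4R)-2,2-dimethyl-1,3-dioxolan-4-yl]-5-[(4-methoxyphenyl)methoxy]-3-methylocta-2,6-dien-1-ol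
Conditions: DIBAL-H, CH2Cl2, −78 °C
Reagents that add atoms: none
Why: 1,2‑Reduction of the enoate by DIBAL-H gives the allylic alcohol and leaves the PMB ether, the acetonide and both alkenes untouched.

Step 11
Reactants: 12 (2Z,5S,6Z)-7-[(4R)-2,2-dimethyl-1,3-dioxolan-4-yl]-5-[(4-methoxyphenyl)methoxy]-3-methylocta-2,6-dien-1-ol
Product: 13 (2Z,5S,6Z)-7-[(4R)-2,2-dimethyl-1,3-dioxolan-4-yl]-5-[(4-methoxyphenyl)methoxy]-3-methylocta-2,6-dienal
Conditions: TEMPO (cat.), PhI(OAc)2, CH2Cl2, rt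
Reagents that add atoms: none
Why: The near‑neutral oxoammonium oxidation should again give the Z‑enal without isomerisation and without attack on the PMB ether.

Step 12
Reactants: 13 (2Z,5S,6Z)-7-[(4R)-2,2-dimethyl-1,3-dioxolan-4-yl]-5-[(4-methoxyphenyl)methoxy]-3-methylocta-2,6-dienal
Product: 15 (3R,4Z,7S,8Z)-9-[(4R)-2,2-dimethyl-1,3-dioxolan-4-yl]-7-[(4-methoxyphenyl)methoxy]-5-methyldeca-4,8-dien-1-yn-3-ol, via silylalkynol 14 (not isolated)
Conditions: Me2Zn, (S,S)-ProPhenol (10 mol %), Ph3P=O (20 mol %), ethynyltrimethylsilane, toluene, 0 °C; then MeOH, K2CO3, rt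
Reagents that add atoms: ethynyltrimethylsilane, C#C[Si](C)(C)C
Why: Zn–ProPhenol‑catalysed asymmetric alkynylation of the enal should set C6 as R under ligand control, and methanolysis then removes the C‑silyl group.

Step 13
Reactants: 15 (3R,4Z,7S,8Z)-9-[(4R)-2,2-dimethyl-1,3-dioxolan-4-yl]-7-[(4-methoxyphenyl)methoxy]-5-methyldeca-4,8-dien-1-yn-3-ol
Product: 16 tert-butyldimethylsilyl ether of 15 at O6
Conditions: TBSCl, imidazole, DMF, rt
Reagents that add atoms: tert-butyldimethylsilyl chloride, CC(C)(C)[Si](C)(C)Cl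
Why: Silylation of the secondary alcohol gives an O6 group that cannot ionise or β‑eliminate in the key step.

Step 14
Reactants: 16 tert-butyldimethylsilyl ether of 15 at O6
Product: 17 (2R,3Z,5S,7Z,9R)-9-[(tert-butyldimethylsilyl)oxy]-5-[(4-methoxyphenyl)methoxy]-3,7-dimethylundeca-3,7-dien-10-yne-1,2-diol
Conditions: CuCl2·2H2O, MeCN, 0 °C → rt
Reagents that add atoms: none
Why: Mild Lewis‑acid hydrolysis of the terminal isopropylidene acetal should free the 8,9‑diol while the secondary TBS ether and the PMB ether survive.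

Step 15
Reactants: 17 (2R,3Z,5S,7Z,9R)-9-[(tert-butyldimethylsilyl)oxy]-5-[(4-methoxyphenyl)methoxy]-3,7-dimethylundeca-3,7-dien-10-yne-1,2-diol
Product: 18 4-methoxybenzylidene acetal of 17 (both epimers at the acetal carbon)
Conditions: 4-methoxybenzaldehyde dimethyl acetal, PPTS (cat.), CH2Cl2, rt
Reagents that add atoms: 4-methoxybenzaldehyde dimethyl acetal, COC(OC)c1ccc(OC)cc1
Why: Acid‑catalysed transacetalisation forms the 2‑aryl‑1,3‑dioxolane, and both acetal epimers converge in the next step.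

Step 16
Reactants: 18 4-methoxybenzylidene acetal of 17
Product: 19 (2R,3Z,5S,7Z,9R)-9-[(tert-butyldimethylsilyl)oxy]-2,5-bis[(4-methoxyphenyl)methoxy]-3,7-dimethylundeca-3,7-dien-10-yn-1-ol
Conditions: DIBAL-H, CH2Cl2, −78 → 0 °C
Reagents that add atoms: none
Why: In the reductive acetal opening, aluminium binds the less hindered O8 and hydride goes to the acetal carbon, so the PMB group should stay on O9 and the primary C8 alcohol is freed.

Step 17
Reactants: 19 (2R,3Z,5S,7Z,9R)-9-[(tert-butyldimethylsilyl)oxy]-2,5-bis[(4-methoxyphenyl)methoxy]-3,7-dimethylundeca-3,7-dien-10-yn-1-ol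
Product: 20 (2R,3Z,5S,7Z,9S)-9-[(tert-butyldimethylsilyl)oxy]-2,5-bis[(4-methoxyphenyl)methoxy]-3,7-dimethyldodeca-3,7,10,11-tetraen-1-ol
Conditions: (CH2O)n, CuI (0.5 equiv), Cy2NH, 1,4-dioxane, reflux
Reagents that add atoms: formaldehyde (as paraformaldehyde), C=O
Why: The Crabbé homologation (Mannich reaction to the propargylic amine, then copper‑mediated 1,5‑hydride shift and fragmentation) turns the terminal alkyne into the terminal allene and adds C13 without touching a stereocentre.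

Step 18
Reactants: 20 (2R,3Z,5S,7Z,9S)-9-[(tert-butyldimethylsilyl)oxy]-2,5-bis[(4-methoxyphenyl)methoxy]-3,7-dimethyldodeca-3,7,10,11-tetraen-1-ol
Product: 21 (2R,3Z,5S,7Z,9S)-9-[(tert-butyldimethylsilyl)oxy]-2,5-bis[(4-methoxyphenyl)methoxy]-3,7-dimethyldodeca-3,7,10,11-tetraenal
Conditions: Dess–Martin periodinane, CH2Cl2, 0 °C; used at once
Reagents that add atoms: none
Why: Dess–Martin oxidation gives the α‑alkoxy aldehyde under non‑basic conditions, which should avoid epimerisation at C9 and migration of the C10=C1 double bond.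

Step 19
Reactants: 21 (2R,3Z,5S,7Z,9S)-9-[(tert-butyldimethylsilyl)oxy]-2,5-bis[(4-methoxyphenyl)methoxy]-3,7-dimethyldodeca-3,7,10,11-tetraenal
Product: 24 (3aR,4R,5Z,8S,9Z,11R,11aR)-4-[(tert-butyldimethylsilyl)oxy]-8,11-bis[(4-methoxyphenyl)methoxy]-6,10-dimethyl-3-methylidene-3a,4,7,8,11,11a-hexahydrocyclodeca[b]furan-2(3H)-one, via nickelalactone 22 (not isolated), via hydroxy acid 23 (not isolated)
Conditions: Ni(cod)2 (1.2 equiv), DBU (2.5 equiv), CO2 (1 atm), THF, 0 °C, 21 added over 8 h to 2 mM; then 1 M HCl, 0 °C → rt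
Reagents that add atoms: carbon dioxide, O=C=O
Why: Proposed new method: Ni(0) couples the terminal C11=C13 π‑bond of the allene with CO2 (C11–C12) to a five‑membered nickelalactone that is an η1/η3 2‑carboxyallyl nickel, whose γ‑carbon C7 then adds to the tethered aldehyde carbon C8 through a six‑membered chair (C7–C8), and acid releases the γ‑hydroxy acid, which lactonises. The closest known reaction types are the Ni(cod)2/DBU carboxylation of terminal allenes with intermolecular trapping of the nickelacycle by aldehydes, and the Cr(II)-mediated intramolecular 2‑(alkoxycarbonyl)allylation that closes ten‑membered germacranolide rings; new here is their union in a ring‑closing mode. The carbocycle closes 10‑exo‑trig at the aldehyde (SE2' at the allyl unit) and the lactone closes 5‑exo‑trig by attack of O8 on C12. For C7/C8, η1–η3–η1 equilibration of the alkylidene geometry should let the reaction funnel through the chair with both ring branches (C6 on C7, C9 on C8) equatorial, which gives the anti adduct and hence the trans‑lactone; at C8 the nickel(II) that carries the aldehyde is expected to chelate the PMB ether oxygen on C9 so that C7 enters anti to C10 (8,9‑syn); at C7 allylic 1,3‑strain against the C11 carboxylate keeps H6 in the alkene plane, the ring bond C6–C5 has to stay gauche to the forming bond, and the OTBS group is then anti to the incoming aldehyde. The step needs γ‑ over α‑attack of the allyl unit (10‑ versus 12‑membered ring), ring closure over oligomerisation, and CO2 capture before Ni(0) touches the aldehyde or the allylic ethers; the SE2' preference of σ‑allyl metals, slow addition to 2 mM, fast carboxylation at 0 °C and a silyl ether rather than an ester on C6 are meant to secure these.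

Step 20
Reactants: 24 TBS/bis‑PMB lactone (name as in step 19)
Product: 25 (3aS,4R,5Z,8S,9Z,11R,11aR)-4-hydroxy-8,11-bis[(4-methoxyphenyl)methoxy]-6,10-dimethyl-3-methylidene-3a,4,7,8,11,11a-hexahydrocyclodeca[b]furan-2(3H)-one
Conditions: HF·pyridine, pyridine, THF, 0 °C → rt
Reagents that add atoms: none
Why: Fluoride cleavage of the silyl ether frees O6 only, since PMB ethers and the α‑methylene lactone are inert to buffered HF·pyridine.

Step 21
Reactants: 25 C6 alcohol (name as in step 20); 26 (2R)-2-methylbutanoic acid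
Product: 27 (3aS,4R,5Z,8S,9Z,11R,11aR)-8,11-bis[(4-methoxyphenyl)methoxy]-6,10-dimethyl-3-methylidene-2-oxo-2,3,3a,4,7,8,11,11a-octahydrocyclodeca[b]furan-4-yl (2R)-2-methylbutanoate
Conditions: EDC·HCl, DMAP (0.2 equiv), CH2Cl2, 0 °C → rt
Reagents that add atoms: none
Why: Steglich esterification acylates the only free hydroxyl, and low temperature with sub‑stoichiometric DMAP is meant to avoid epimerisation α to the acyl carbonyl.

Step 22
Reactants: 27 bis‑PMB ester (name as in step 21)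
Product: 28 (3aS,4R,5Z,8S,9Z,11R,11aR)-8,11-dihydroxy-6,10-dimethyl-3-methylidene-2-oxo-2,3,3a,4,7,8,11,11a-octahydrocyclodeca[b]furan-4-yl (2R)-2-methylbutanoate
Conditions: DDQ, CH2Cl2/pH 7 buffer (10:1), 0 °C
Reagents that add atoms: none
Why: Oxidative cleavage of both PMB ethers by DDQ (hydride abstraction, then hydrolysis of the oxocarbenium ion) should release the two allylic alcohols without touching the ester or the enoate.

**Compound list**

1 | methyl (4S)-2,2-dimethyl-1,3-dioxolane-4-carboxylate | COC(=O)[C@@H]1COC(C)(C)O1 | starting material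
2 | (4S)-2,2-dimethyl-1,3-dioxolane-4-carbaldehyde | O=C[C@@H]1COC(C)(C)O1 | intermediate
3 | (4R)-4-ethynyl-2,2-dimethyl-1,3-dioxolane | C#C[C@@H]1COC(C)(C)O1 | intermediate
4 | methyl 3-[(4R)-2,2-dimethyl-1,3-dioxolan-4-yl]prop-2-ynoate | COC(=O)C#C[C@@H]1COC(C)(C)O1 | intermediate
5 | methyl (2Z)-3-[(4R)-2,2-dimethyl-1,3-dioxolan-4-yl]but-2-enoate | COC(=O)/C=C(/C)[C@@H]1COC(C)(C)O1 | intermediate
6 | (2Z)-3-[(4R)-2,2-dimethyl-1,3-dioxolan-4-yl]but-2-en-1-ol | OC/C=C(/C)[C@@H]1COC(C)(C)O1 | intermediate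
7 | (2Z)-3-[(4R)-2,2-dimethyl-1,3-dioxolan-4-yl]but-2-enal | O=C/C=C(/C)[C@@H]1COC(C)(C)O1 | intermediate
8 | (4S,5Z)-6-[(4R)-2,2-dimethyl-1,3-dioxolan-4-yl]hept-5-en-1-yn-4-ol | C#CC[C@H](O)/C=C(/C)[C@@H]1COC(C)(C)O1 | intermediate
9 | (4R)-4-[(2Z,4S)-4-[(4-methoxyphenyl)methoxy]hept-2-en-6-yn-2-yl]-2,2-dimethyl-1,3-dioxolane | C#CC[C@H](OCc1ccc(OC)cc1)/C=C(/C)[C@@H]1COC(C)(C)O1 | intermediate
10 | methyl (5S,6Z)-7-[(4R)-2,2-dimethyl-1,3-dioxolan-4-yl]-5-[(4-methoxyphenyl)methoxy]oct-6-en-2-ynoate | COC(=O)C#CC[C@H](OCc1ccc(OC)cc1)/C=C(/C)[C@@H]1COC(C)(C)O1 | intermediate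
11 | methyl (2Z,5S,6Z)-7-[(4R)-2,2-dimethyl-1,3-dioxolan-4-yl]-5-[(4-methoxyphenyl)methoxy]-3-methylocta-2,6-dienoate | COC(=O)/C=C(/C)C[C@H](OCc1ccc(OC)cc1)/C=C(/C)[C@@H]1COC(C)(C)O1 | intermediate
12 | (2Z,5S,6Z)-7-[(4R)-2,2-dimethyl-1,3-dioxolan-4-yl]-5-[(4-methoxyphenyl)methoxy]-3-methylocta-2,6-dien-1-ol | OC/C=C(/C)C[C@H](OCc1ccc(OC)cc1)/C=C(/C)[C@@H]1COC(C)(C)O1 | intermediate
13 | (2Z,5S,6Z)-7-[(4R)-2,2-dimethyl-1,3-dioxolan-4-yl]-5-[(4-methoxyphenyl)methoxy]-3-methylocta-2,6-dienal | O=C/C=C(/C)C[C@H](OCc1ccc(OC)cc1)/C=C(/C)[C@@H]1COC(C)(C)O1 | intermediate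
14 | (3R,4Z,7S,8Z)-9-[(4R)-2,2-dimethyl-1,3-dioxolan-4-yl]-7-[(4-methoxyphenyl)methoxy]-5-methyl-1-(trimethylsilyl)deca-4,8-dien-1-yn-3-ol | C[Si](C)(C)C#C[C@H](O)/C=C(/C)C[C@H](OCc1ccc(OC)cc1)/C=C(/C)[C@@H]1COC(C)(C)O1 | intermediate
15 | (3R,4Z,7S,8Z)-9-[(4R)-2,2-dimethyl-1,3-dioxolan-4-yl]-7-[(4-methoxyphenyl)methoxy]-5-methyldeca-4,8-dien-1-yn-3-ol | C#C[C@H](O)/C=C(/C)C[C@H](OCc1ccc(OC)cc1)/C=C(/C)[C@@H]1COC(C)(C)O1 | intermediate
16 | tert-butyldimethylsilyl ether of 15 at the propargylic oxygen (O6) | C#C[C@H](O[Si](C)(C)C(C)(C)C)/C=C(/C)C[C@H](OCc1ccc(OC)cc1)/C=C(/C)[C@@H]1COC(C)(C)O1 | intermediate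
17 | (2R,3Z,5S,7Z,9R)-9-[(tert-butyldimethylsilyl)oxy]-5-[(4-methoxyphenyl)methoxy]-3,7-dimethylundeca-3,7-dien-10-yne-1,2-diol | C#C[C@H](O[Si](C)(C)C(C)(C)C)/C=C(/C)C[C@H](OCc1ccc(OC)cc1)/C=C(/C)[C@@H](O)CO | intermediate
18 | 1,2-O-(4-methoxybenzylidene) acetal of 17 (epimers at the acetal carbon) | C#C[C@H](O[Si](C)(C)C(C)(C)C)/C=C(/C)C[C@H](OCc1ccc(OC)cc1)/C=C(/C)[C@@H]1COC(c2ccc(OC)cc2)O1 | intermediate
19 | (2R,3Z,5S,7Z,9R)-9-[(tert-butyldimethylsilyl)oxy]-2,5-bis[(4-methoxyphenyl)methoxy]-3,7-dimethylundeca-3,7-dien-10-yn-1-ol | C#C[C@H](O[Si](C)(C)C(C)(C)C)/C=C(/C)C[C@H](OCc1ccc(OC)cc1)/C=C(/C)[C@@H](OCc1ccc(OC)cc1)CO | intermediate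
20 | (2R,3Z,5S,7Z,9S)-9-[(tert-butyldimethylsilyl)oxy]-2,5-bis[(4-methoxyphenyl)methoxy]-3,7-dimethyldodeca-3,7,10,11-tetraen-1-ol | C=C=C[C@H](O[Si](C)(C)C(C)(C)C)/C=C(/C)C[C@H](OCc1ccc(OC)cc1)/C=C(/C)[C@@H](OCc1ccc(OC)cc1)CO | intermediate
21 | (2R,3Z,5S,7Z,9S)-9-[(tert-butyldimethylsilyl)oxy]-2,5-bis[(4-methoxyphenyl)methoxy]-3,7-dimethyldodeca-3,7,10,11-tetraenal | C=C=C[C@H](O[Si](C)(C)C(C)(C)C)/C=C(/C)C[C@H](OCc1ccc(OC)cc1)/C=C(/C)[C@@H](OCc1ccc(OC)cc1)C=O | intermediate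
22 | nickelalactone of 21: 1-oxa-2-nickelacyclopentan-5-one with Ni on C13 and O, C11 in the ring, exocyclic C11=C7 alkylidene carrying the chain of 21 | O=C1O[Ni]CC1=C[C@H](O[Si](C)(C)C(C)(C)C)/C=C(/C)C[C@H](OCc2ccc(OC)cc2)/C=C(/C)[C@@H](OCc2ccc(OC)cc2)C=O | intermediate
23 | 2-[(3Z,7Z)-2-[(tert-butyldimethylsilyl)oxy]-10-hydroxy-5,9-bis[(4-methoxyphenyl)methoxy]-4,8-dimethylcyclodeca-3,7-dien-1-yl]prop-2-enoic acid, configured at all five ring stereocentres as in 24 | C=C(C(=O)O)[C@H]1[C@H](O[Si](C)(C)C(C)(C)C)/C=C(/C)C[C@H](OCc2ccc(OC)cc2)/C=C(/C)[C@@H](OCc2ccc(OC)cc2)[C@@H]1O | intermediate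
24 | (3aR,4R,5Z,8S,9Z,11R,11aR)-4-[(tert-butyldimethylsilyl)oxy]-8,11-bis[(4-methoxyphenyl)methoxy]-6,10-dimethyl-3-methylidene-3a,4,7,8,11,11a-hexahydrocyclodeca[b]furan-2(3H)-one | C=C1C(=O)O[C@@H]2[C@@H]1[C@H](O[Si](C)(C)C(C)(C)C)/C=C(/C)C[C@H](OCc1ccc(OC)cc1)/C=C(/C)[C@H]2OCc1ccc(OC)cc1 | intermediate
25 | (3aS,4R,5Z,8S,9Z,11R,11aR)-4-hydroxy-8,11-bis[(4-methoxyphenyl)methoxy]-6,10-dimethyl-3-methylidene-3a,4,7,8,11,11a-hexahydrocyclodeca[b]furan-2(3H)-one | C=C1C(=O)O[C@@H]2[C@@H]1[C@H](O)/C=C(/C)C[C@H](OCc1ccc(OC)cc1)/C=C(/C)[C@H]2OCc1ccc(OC)cc1 | intermediate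
26 | (2R)-2-methylbutanoic acid | CC[C@@H](C)C(=O)O | starting material
27 | (3aS,4R,5Z,8S,9Z,11R,11aR)-8,11-bis[(4-methoxyphenyl)methoxy]-6,10-dimethyl-3-methylidene-2-oxo-2,3,3a,4,7,8,11,11a-octahydrocyclodeca[b]furan-4-yl (2R)-2-methylbutanoate | C=C1C(=O)O[C@@H]2[C@@H]1[C@H](OC(=O)[C@H](C)CC)/C=C(/C)C[C@H](OCc1ccc(OC)cc1)/C=C(/C)[C@H]2OCc1ccc(OC)cc1 | intermediate
28 | (3aS,4R,5Z,8S,9Z,11R,11aR)-8,11-dihydroxy-6,10-dimethyl-3-methylidene-2-oxo-2,3,3a,4,7,8,11,11a-octahydrocyclodeca[b]furan-4-yl (2R)-2-methylbutanoate | C=C1C(=O)O[C@@H]2[C@@H]1[C@H](OC(=O)[C@H](C)CC)/C=C(/C)C[C@H](O)/C=C(/C)[C@H]2O | target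

**Totals**
Total step count: 22. Longest linear sequence: 22 steps (1 → 28); 26 is purchased.

**Steps most likely to fail**

1. Step 19 (Proposed new method). What may go wrong: the allyl nickel may add between molecules or through its CH2 terminus; Ni(0) may engage the aldehyde or the allylic ethers before CO2 is captured; DBU may move the C10=C1 double bond into conjugation or epimerise C9; the ring may close with the wrong facial sense at C7 or C8. Fallback with known chemistry, setting out from 19 and returning at 24: the 2‑(methoxycarbonyl)allyl unit is built first and the ring is closed by a Cr(II)-mediated intramolecular allylation, a reaction type precedented for ten‑membered germacranolide rings. TESCl/imidazole gives triethylsilyl ether F1; n‑BuLi then ClCO2Me gives ynoate F2; hydroalumination with DIBAL-H/NMO and trapping of the α‑alumino acrylate with formaldehyde gives (Z)-2-(hydroxymethyl) enoate F3; CBr4/PPh3 gives allylic bromide F4; HF·pyridine/pyridine removes the primary TES group to give bromo alcohol F5; Dess–Martin oxidation gives bromo aldehyde F6; CrCl2 in THF at high dilution, then acid, should close carbocycle and lactone to 24.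

2. Step 6. What may go wrong: Brønsted‑acid‑induced Z→E isomerisation of the enal, or poor facial selectivity on a β,β‑disubstituted enal. Fallback, setting out from 7 and returning at 9: an auxiliary‑controlled acetate aldol followed by one‑carbon homologation. The titanium enolate of (4R)-3-acetyl-4-benzyl-1,3-thiazolidine-2-thione (TiCl4, iPr2NEt; auxiliary antipode chosen for 2S) adds to 7 to give aldol adduct F7; PMB trichloroacetimidate with catalytic La(OTf)3 gives PMB ether F8; DIBAL-H at −78 °C releases the auxiliary and gives β‑alkoxy aldehyde F9; Bestmann–Ohira homologation gives 9.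

3. Step 12. What may go wrong: slow addition and poor facial control with the hindered Z‑enal, with the C6 epimer carried forward. Fallback, setting out from 13 and returning at 15: the stereocentre is set by reduction instead of addition. Lithium (trimethylsilyl)acetylide adds to 13 to give silylalkynol epimers F10; MnO2 gives ynone F11; Noyori transfer hydrogenation (Ru–TsDPEN, iPrOH; antipode chosen for 6R) gives 14, which is desilylated with K2CO3/MeOH to 15.

**Further compounds**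

F1 | step 19 | triethylsilyl ether of 19 at O8 | C#C[C@H](O[Si](C)(C)C(C)(C)C)/C=C(/C)C[C@H](OCc1ccc(OC)cc1)/C=C(/C)[C@@H](OCc1ccc(OC)cc1)CO[Si](CC)(CC)CC
F2 | step 19 | methyl ynoate from F1 (CO2Me on the former terminal alkyne carbon C11) | COC(=O)C#C[C@H](O[Si](C)(C)C(C)(C)C)/C=C(/C)C[C@H](OCc1ccc(OC)cc1)/C=C(/C)[C@@H](OCc1ccc(OC)cc1)CO[Si](CC)(CC)CC
F3 | step 19 | methyl (2Z)-2-(hydroxymethyl)alk-2-enoate from F2 (C6 cis to the ester) | OC/C(C(=O)OC)=C/[C@H](O[Si](C)(C)C(C)(C)C)/C=C(/C)C[C@H](OCc1ccc(OC)cc1)/C=C(/C)[C@@H](OCc1ccc(OC)cc1)CO[Si](CC)(CC)CC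
F4 | step 19 | methyl (2E)-2-(bromomethyl)alk-2-enoate from F3 | BrC/C(C(=O)OC)=C/[C@H](O[Si](C)(C)C(C)(C)C)/C=C(/C)C[C@H](OCc1ccc(OC)cc1)/C=C(/C)[C@@H](OCc1ccc(OC)cc1)CO[Si](CC)(CC)CC
F5 | step 19 | bromo alcohol: F4 with free primary hydroxyl at C8 | BrC/C(C(=O)OC)=C/[C@H](O[Si](C)(C)C(C)(C)C)/C=C(/C)C[C@H](OCc1ccc(OC)cc1)/C=C(/C)[C@@H](OCc1ccc(OC)cc1)CO
F6 | step 19 | bromo aldehyde: F5 oxidised at C8 | BrC/C(C(=O)OC)=C/[C@H](O[Si](C)(C)C(C)(C)C)/C=C(/C)C[C@H](OCc1ccc(OC)cc1)/C=C(/C)[C@@H](OCc1ccc(OC)cc1)C=O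
F7 | step 6 | (3S,4Z)-aldol adduct of 7 with (4R)-3-acetyl-4-benzyl-1,3-thiazolidine-2-thione | O=C(C[C@H](O)/C=C(/C)[C@@H]1COC(C)(C)O1)N1[C@H](Cc2ccccc2)CSC1=S
F8 | step 6 | PMB ether of F7 | O=C(C[C@H](OCc1ccc(OC)cc1)/C=C(/C)[C@@H]1COC(C)(C)O1)N1[C@H](Cc2ccccc2)CSC1=S
F9 | step 6 | (3S,4Z)-5-[(4R)-2,2-dimethyl-1,3-dioxolan-4-yl]-3-[(4-methoxyphenyl)methoxy]hex-4-enal | O=CC[C@H](OCc1ccc(OC)cc1)/C=C(/C)[C@@H]1COC(C)(C)O1
F10 | step 12 | C3 epimers of 14 (silylalkynol from achiral acetylide addition) | C[Si](C)(C)C#CC(O)/C=C(/C)C[C@H](OCc1ccc(OC)cc1)/C=C(/C)[C@@H]1COC(C)(C)O1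
F11 | step 12 | (4Z,7S,8Z)-9-[(4R)-2,2-dimethyl-1,3-dioxolan-4-yl]-7-[(4-methoxyphenyl)methoxy]-5-methyl-1-(trimethylsilyl)deca-4,8-dien-1-yn-3-one | C[Si](C)(C)C#CC(=O)/C=C(/C)C[C@H](OCc1ccc(OC)cc1)/C=C(/C)[C@@H]1COC(C)(C)O1
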